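**Retrosynthetic overview**

1. The target is the 7-O-ether of 7-hydroxy-8-methoxycoumarin with a (2E,5S,6S)-5,6-dihydroxy-3,7-dimethylocta-2,7-dienyl chain (C1' = OCH2 … C8' = CH2=). The last step only removes two silyl groups from the diol.
2. Key disconnection C1'–C2': a three-component union of a terminal alkyne (C2'–C8'), a methyl group from Me3Al (the C3' methyl) and an aryloxymethyl chloride (C1' with the whole coumarin), by Zr-catalysed syn-methylalumination and alkylation of the alkenylalane in the same flask.
3. Enabling feature: C2'=C3' is an (E)-2-methylalk-1-enyl unit whose C3' methyl and C1' are cis, the retron of syn-methylmetalation of a terminal alkyne. C1' is a methylene on the C7 oxygen of the chromen-2-one, i.e. a carbon at the formaldehyde oxidation level that can act as an aryloxymethyl cation.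
4. Alkyne fragment from prenal: catalytic asymmetric propargylation sets C5'; a hydroxyl-directed singlet-oxygen ene reaction sets C6' and creates the isopropenyl group; then bis-silylation.
5. Electrophile from 7-hydroxy-8-methoxycoumarin via its methylthiomethyl ether and sulfuryl chloride. No ring is formed in the route: the chromen-2-one bicycle is bought intact.

Key step: step 6

Assumptions: 7-hydroxy-8-methoxycoumarin is taken as a purchasable compound. The sense of induction of the phosphoric acid in step 1 is taken to be the one found with aryl and alkenyl aldehydes ((S)-acid, Si-face attack); if it is the opposite, the antipodal acid is used.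

**Route**

Step 1
Reactants: 1 3-methylbut-2-enal (prenal); 2 allenylboronic acid pinacol ester
Product: 4 (S)-6-methylhept-5-en-1-yn-4-ol, via pinacol borate ester 3 (not isolated)
Conditions: (S)-TRIP phosphoric acid (10 mol %), 4 Å MS, toluene, 0 °C; aq. NaHCO3 work-up
Reagents that add atoms: none
Why: Chiral phosphoric acid-catalysed asymmetric propargylation of an aldehyde with an allenylboronate (closed six-membered SE2' transition state, acid hydrogen-bonded to a boronate oxygen and the formyl C–H); the catalyst should direct addition to the Si face of the enal and set the carbinol carbon as S, and borate 3 is hydrolysed on work-up.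

Step 2
Reactants: 4 (S)-6-methylhept-5-en-1-yn-4-ol
Product: 6 (3S,4S)-2-methylhept-1-en-6-yne-3,4-diol, via allylic hydroperoxide 5 (not isolated)
Conditions: O2, tetraphenylporphyrin (cat.), white LED, CH2Cl2, −20 °C; then PPh3, 0 °C
Reagents that add atoms: dioxygen, O=O
Why: Schenck ene reaction of singlet oxygen with a chiral allylic alcohol: in the conformer that minimises A(1,3) strain against the cis methyl group the hydroxyl steers 1O2 to its own face by hydrogen bonding, oxygen adds at the olefinic CH with hydrogen abstraction from a methyl group, so the threo (3S,4S) hydroperoxide with the isopropenyl group should predominate, and PPh3 reduces the O–O bond without touching either stereocentre.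

Step 3
Reactants: 6 (3S,4S)-2-methylhept-1-en-6-yne-3,4-diol
Product: 7 (3S,4S)-3,4-bis[(tert-butyldimethylsilyl)oxy]-2-methylhept-1-en-6-yne
Conditions: TBSOTf (2.5 equiv), 2,6-lutidine, CH2Cl2, −78 → 0 °C
Reagents that add atoms: tert-butyldimethylsilyl trifluoromethanesulfonate, CC(C)(C)[Si](C)(C)OS(=O)(=O)C(F)(F)F
Why: Standard silylation of a hindered vicinal diol with a silyl triflate; the silyl ethers are inert to Me3Al and keep the oxygens from being alkylated in step 6.

Step 4
Reactants: 8 7-hydroxy-8-methoxy-2H-chromen-2-one
Product: 9 8-methoxy-7-[(methylsulfanyl)methoxy]-2H-chromen-2-one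
Conditions: NaH, ClCH2SMe, NaI (cat.), DMF, 0 °C → rt
Reagents that add atoms: chloromethyl methyl sulfide, CSCCl
Why: Williamson O-alkylation of the acidic 7-hydroxycoumarin phenoxide with an α-chloro sulfide, assisted by Finkelstein exchange with iodide.

Step 5
Reactants: 9 8-methoxy-7-[(methylsulfanyl)methoxy]-2H-chromen-2-one
Product: 10 7-(chloromethoxy)-8-methoxy-2H-chromen-2-one
Conditions: SO2Cl2 (1.05 equiv), CH2Cl2, 0 °C → rt; concentrated, co-evaporated with toluene, used at once
Reagents that add atoms: sulfuryl chloride, O=S(=O)(Cl)Cl
Why: Chlorinolysis of an O,S-acetal (aryl methylthiomethyl ether to aryl chloromethyl ether): the sulfide sulfur is chlorinated, the chlorosulfonium ion fragments to the aryloxycarbenium ion and MeSCl, and chloride returns to carbon; the sulfur is far more nucleophilic than the electron-poor coumarin.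

Step 6
Reactants: 7 (3S,4S)-3,4-bis[(tert-butyldimethylsilyl)oxy]-2-methylhept-1-en-6-yne; 10 7-(chloromethoxy)-8-methoxy-2H-chromen-2-one
Product: 12 7-{[(2E,5S,6S)-5,6-bis[(tert-butyldimethylsilyl)oxy]-3,7-dimethylocta-2,7-dien-1-yl]oxy}-8-methoxy-2H-chromen-2-one, via alkenyldimethylalane 11 (not isolated)
Conditions: Me3Al (2.0 equiv), Cp2ZrCl2 (0.25 equiv), CH2Cl2, 0 °C → rt; volatiles removed in vacuo; then 10 (1.3 equiv), CH2Cl2, −20 → 0 °C; aq. Rochelle salt
Reagents that add atoms: trimethylaluminium, C[Al](C)C
Why: Cp2ZrCl2 and Me3Al form a chloride-bridged Zr–Al methylzirconocene that adds Me–Zr syn across the terminal alkyne of 7 with methyl on the internal carbon, and Zr-to-Al exchange gives alkenylalane 11 and returns the catalyst (Negishi carboalumination). After removal of excess Me3Al, aluminium assists ionisation of the C–Cl bond of 10, and the aryloxycarbenium ion pair is captured at the aluminium-bearing sp2 carbon with retention (SE2), which forms the C1'–C2' bond and releases Me2AlCl. The closest known reaction type is the one-flask zirconium-catalysed methylalumination of a terminal alkyne followed by alkylation of the alkenylalane with chloromethyl methyl ether to give an (E)-3-methylallyl ether; here an aryl chloromethyl ether takes the place of the methyl one. No ring is closed and no sp3 stereocentre is made: the only new stereo-element, the E geometry of C2'=C3', follows from syn carbometalation and retentive substitution, which place the new C3' methyl and C1' cis. The selectivity needed is methyl to the internal alkyne carbon (secured by the terminal alkyne), alkyne over the 1,1-disubstituted isopropenyl olefin (inert to Cp2ZrCl2/Me3Al), alkenyl over methyl transfer from aluminium (the sp2 C–Al bond is the more reactive one and free Me3Al is stripped) and attack at the oxocarbenium carbon in preference to the coumarin lactone (alkenylalanes leave esters untouched at 0 °C). The two silyl ethers keep the C5' and C6' oxygens from being alkylated, so both stereocentres pass through unchanged.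

Step 7
Reactants: 12 7-{[(2E,5S,6S)-5,6-bis[(tert-butyldimethylsilyl)oxy]-3,7-dimethylocta-2,7-dien-1-yl]oxy}-8-methoxy-2H-chromen-2-one
Product: 13 7-{[(2E,5S,6S)-5,6-dihydroxy-3,7-dimethylocta-2,7-dien-1-yl]oxy}-8-methoxy-2H-chromen-2-one (target)
Conditions: TBAF (4 equiv), AcOH (4 equiv), THF, 0 °C → rt
Reagents that add atoms: none
Why: Fluoride-mediated cleavage of the two secondary silyl ethers, buffered with acetic acid so that the lactone and the allylic aryl ether are not exposed to free alkoxide; no stereocentre or olefin is affected.

**Compound list**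

1 | 3-methylbut-2-enal (prenal) | CC(C)=CC=O | starting material
2 | allenylboronic acid pinacol ester [4,4,5,5-tetramethyl-2-(propa-1,2-dien-1-yl)-1,3,2-dioxaborolane] | C=C=CB1OC(C)(C)C(C)(C)O1 | starting material
3 | pinacol borate ester of (S)-6-methylhept-5-en-1-yn-4-ol | CC(C)=C[C@@H](OB1OC(C)(C)C(C)(C)O1)CC#C | intermediate
4 | (S)-6-methylhept-5-en-1-yn-4-ol | CC(C)=C[C@@H](O)CC#C | intermediate
5 | (3S,4S)-3-hydroperoxy-2-methylhept-1-en-6-yn-4-ol | C=C(C)[C@H](OO)[C@@H](O)CC#C | intermediate
6 | (3S,4S)-2-methylhept-1-en-6-yne-3,4-diol | C=C(C)[C@H](O)[C@@H](O)CC#C | intermediate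
7 | (3S,4S)-3,4-bis[(tert-butyldimethylsilyl)oxy]-2-methylhept-1-en-6-yne | C=C(C)[C@H](O[Si](C)(C)C(C)(C)C)[C@@H](O[Si](C)(C)C(C)(C)C)CC#C | intermediate
8 | 7-hydroxy-8-methoxy-2H-chromen-2-one | Oc1ccc2ccc(=O)oc2c1OC | starting material
9 | 8-methoxy-7-[(methylsulfanyl)methoxy]-2H-chromen-2-one | CSCOc1ccc2ccc(=O)oc2c1OC | intermediate
10 | 7-(chloromethoxy)-8-methoxy-2H-chromen-2-one | ClCOc1ccc2ccc(=O)oc2c1OC | intermediate
11 | [(1E,4S,5S)-4,5-bis[(tert-butyldimethylsilyl)oxy]-2,6-dimethylhepta-1,6-dien-1-yl]dimethylalane | C=C(C)[C@H](O[Si](C)(C)C(C)(C)C)[C@@H](O[Si](C)(C)C(C)(C)C)C/C(C)=C/[Al](C)C | intermediate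
12 | 7-{[(2E,5S,6S)-5,6-bis[(tert-butyldimethylsilyl)oxy]-3,7-dimethylocta-2,7-dien-1-yl]oxy}-8-methoxy-2H-chromen-2-one | C=C(C)[C@H](O[Si](C)(C)C(C)(C)C)[C@@H](O[Si](C)(C)C(C)(C)C)C/C(C)=C/COc1ccc2ccc(=O)oc2c1OC | intermediate
13 | 7-{[(2E,5S,6S)-5,6-dihydroxy-3,7-dimethylocta-2,7-dien-1-yl]oxy}-8-methoxy-2H-chromen-2-one | C=C(C)[C@H](O)[C@@H](O)C/C(C)=C/COc1ccc2ccc(=O)oc2c1OC | target

**Step count and risks**

Total step count: 7. Longest linear sequence: 5 steps (steps 1, 2, 3, 6, 7 from prenal).

Steps most likely to fail:

Step 6. The alkylation may be outrun by methyl transfer from aluminium to the oxocarbenium ion, by capture of that ion by the isopropenyl olefin, or by Lewis-acid ionisation of the allylic aryl ether once it has formed. The fallback sets out from 7. Carboalumination as in step 6 gives 11, which is converted with n-BuLi (hexane/THF, −78 → 0 °C) into lithium [(1E,4S,5S)-4,5-bis[(tert-butyldimethylsilyl)oxy]-2,6-dimethylhepta-1,6-dien-1-yl](butyl)dimethylalanate F1. Treatment with paraformaldehyde should give, after aqueous work-up, (2E,5S,6S)-5,6-bis[(tert-butyldimethylsilyl)oxy]-3,7-dimethylocta-2,7-dien-1-ol F2. Mitsunobu etherification of F2 with phenol 8 (PPh3, DIAD, THF, 0 °C → rt) forms the aryl ether at the primary allylic carbon and comes back to the route at 12.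

Step 2. Facial control of oxygen delivery may be incomplete (erythro diol), or the ene reaction may abstract the carbinol hydrogen instead of a methyl hydrogen. The fallback sets out from 4. Hydroxyl-directed epoxidation with mCPBA (NaHCO3, CH2Cl2, 0 °C), which is threo-selective for allylic alcohols with a cis substituent for the same A(1,3) reason, should give (1S)-1-[(2R)-3,3-dimethyloxiran-2-yl]but-3-yn-1-ol F3. Base-mediated isomerisation of the trisubstituted epoxide to the allylic alcohol (excess diethylaluminium 2,2,6,6-tetramethylpiperidide, toluene, 0 °C; removal of a methyl proton, the C–O bond at the secondary carbon stays) comes back to the route at 6.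

Step 1. Enantiofacial discrimination may be low with a β,β-disubstituted enal, or the acid-labile allylic borate or alcohol may ionise under the Brønsted acid. The fallback sets out from 1. Zinc-mediated Barbier propargylation with propargyl bromide (Zn, THF/sat. aq. NH4Cl, 0 °C) gives racemic 6-methylhept-5-en-1-yn-4-ol F4. Lipase-catalysed kinetic resolution (Burkholderia cepacia lipase, vinyl acetate, MTBE, 30 °C, stopped near half conversion) should acylate the (R)-enantiomer, by the empirical size rule for secondary alcohols (2-methylprop-1-enyl as the large and propargyl as the medium group), to (R)-6-methylhept-5-en-1-yn-4-yl acetate F5. The remaining (S)-alcohol is separated by chromatography and comes back to the route at 4.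

**Further compounds**

F1 | step 6 | lithium [(1E,4S,5S)-4,5-bis[(tert-butyldimethylsilyl)oxy]-2,6-dimethylhepta-1,6-dien-1-yl](butyl)dimethylalanate | C=C(C)[C@H](O[Si](C)(C)C(C)(C)C)[C@@H](O[Si](C)(C)C(C)(C)C)C/C(C)=C/[Al-](C)(C)CCCC.[Li+]
F2 | step 6 | (2E,5S,6S)-5,6-bis[(tert-butyldimethylsilyl)oxy]-3,7-dimethylocta-2,7-dien-1-ol | C=C(C)[C@H](O[Si](C)(C)C(C)(C)C)[C@@H](O[Si](C)(C)C(C)(C)C)C/C(C)=C/CO
F3 | step 2 | (1S)-1-[(2R)-3,3-dimethyloxiran-2-yl]but-3-yn-1-ol | CC1(C)[C@H](O1)[C@@H](O)CC#C
F4 | step 1 | racemic 6-methylhept-5-en-1-yn-4-ol | CC(C)=CC(O)CC#C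
F5 | step 1 | (R)-6-methylhept-5-en-1-yn-4-yl acetate | CC(C)=C[C@H](OC(C)=O)CC#C
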